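**Plan**

1. Chain numbered from the ketone carbon (C1) to the methyl carbon (C20). The retrosynthesis cuts aryl–C1 (aryllithium on a Weinreb amide), then C10–C11, then C6–C7 and C12–C13 (copper acetylide alkylations), then C15–C16 (acetylide opening of an epoxide).
2. Enabling feature: C7, C10 and C13 are methylenes each held between two Z-olefins (C5=C6, C8=C9, C11=C12, C14=C15). Raising all four olefins to triple bonds makes C10 a primary propargylic electrophile and C11 an acetylide carbon, so both C10 halves are simple skipped diynes.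
3. Forward: the left half C11–C20 comes from (R)-1,2-epoxypentane, the right half C1–C10 from hex-5-ynoic acid and 4-chlorobut-2-yn-1-ol. Their union gives the whole C20 chain as a skipped tetrayne.
4. One cis-semihydrogenation then removes the four helper triple bonds and sets all four Z-olefins together. The phloroglucinol ring is attached last and one acid step frees the four hydroxyls.
5. Stereochemistry: C17 (R) is bought with the epoxide and never touched. The four Z geometries come from syn delivery of H2 on the catalyst surface.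

Key step: step 8

Remark on the chemistry: (R)-1,2-epoxypentane is taken as commercially available as the single enantiomer.

**Route**

Step 1
Reactants: 1 (R)-1,2-epoxypentane
Product: 2 (R)-hept-1-yn-4-ol
Conditions: LiC≡CH·H2NCH2CH2NH2, DMSO, 0 °C to rt; H2O
Reagents that add atoms: LiC≡CH·H2NCH2CH2NH2 (lithium acetylide–ethylenediamine complex), [Li]C#C.NCCN
Why: Acetylide opening of a terminal epoxide (SN2) occurs only at the unhindered CH2 carbon, so the C–O bond at the stereocentre is never broken and the (R) configuration of 1 is carried unchanged into C17.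

Step 2
Reactants: 2 (R)-hept-1-yn-4-ol
Product: 3 (R)-tert-butyl(hept-1-yn-4-yloxy)dimethylsilane
Conditions: TBSCl, imidazole, DMF, rt
Reagents that add atoms: TBSCl (tert-butyldimethylsilyl chloride), CC(C)(C)[Si](C)(C)Cl
Why: Imidazole-promoted silylation of a secondary alcohol gives a TBS ether that should survive carbonate, monovalent copper, hydrogenation and aryllithium and be removed in the final acid step.

Step 3
Reactants: 3 (R)-tert-butyl(hept-1-yn-4-yloxy)dimethylsilane; 4 3-bromo-1-(trimethylsilyl)prop-1-yne
Product: 7 (R)-tert-butyldimethyl{[10-(trimethylsilyl)deca-6,9-diyn-4-yl]oxy}silane, via (R)-4-(tert-butyldimethylsilyloxy)hept-1-ynylcopper 5 (not isolated), via 3-iodo-1-(trimethylsilyl)prop-1-yne 6 (not isolated)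
Conditions: CuI, NaI, K2CO3, DMF, rt, Ar
Reagents that add atoms: none
Why: Copper acetylide alkylation of a terminal alkyne with a primary propargylic halide (halide exchange to iodide 6, then SN2 coupling with acetylide 5) is the standard route to skipped diynes, and the C-silyl cap keeps the new alkyne terminus from reacting again.

Step 4
Reactants: 7 (R)-tert-butyldimethyl{[10-(trimethylsilyl)deca-6,9-diyn-4-yl]oxy}silane
Product: 8 (R)-tert-butyl(deca-6,9-diyn-4-yloxy)dimethylsilane
Conditions: AgNO3 (0.1 equiv), CH2Cl2/MeOH/H2O, rt, dark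
Reagents that add atoms: none
Why: Silver-catalysed protiodesilylation of an alkynylsilane (a silver acetylide that is protonated by water) runs without base, so the base-labile 1,4-diyne should not drift to an allene and the O-silyl ether should stay in place.

Step 5
Reactants: 9 hex-5-ynoic acid
Product: 11 N-methoxy-N-methylhex-5-ynamide, via 1-(hex-5-ynoyl)imidazole 10 (not isolated)
Conditions: CDI, CH2Cl2, rt; then MeNHOMe·HCl, rt
Reagents that add atoms: N,O-dimethylhydroxylamine hydrochloride, CNOC.Cl
Why: Carboxyl activation as the acyl imidazole followed by aminolysis is the routine Weinreb amide synthesis and leaves the terminal alkyne untouched.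

Step 6
Reactants: 11 N-methoxy-N-methylhex-5-ynamide; 12 4-chlorobut-2-yn-1-ol
Product: 15 10-hydroxy-N-methoxy-N-methyldeca-5,8-diynamide, via 6-[methoxy(methyl)amino]-6-oxohex-1-ynylcopper 13 (not isolated), via 4-iodobut-2-yn-1-ol 14 (not isolated)
Conditions: CuI, NaI, K2CO3, DMF, rt, Ar
Reagents that add atoms: none
Why: The same copper acetylide alkylation (chloride-to-iodide exchange giving 14, then SN2 coupling with acetylide 13) tolerates the free primary alcohol and the Weinreb amide and builds the C5–C10 skipped diyne.

Step 7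
Reactants: 15 10-hydroxy-N-methoxy-N-methyldeca-5,8-diynamide
Product: 16 10-bromo-N-methoxy-N-methyldeca-5,8-diynamide
Conditions: CBr4, PPh3, CH2Cl2, −20 to 0 °C
Reagents that add atoms: CBr4 (tetrabromomethane), BrC(Br)(Br)Br
Why: Appel bromination converts the primary propargylic alcohol into the bromide under neutral conditions by SN2 displacement of the oxyphosphonium group, which avoids allenyl rearrangement.

Step 8
Reactants: 8 (R)-tert-butyl(deca-6,9-diyn-4-yloxy)dimethylsilane; 16 10-bromo-N-methoxy-N-methyldeca-5,8-diynamide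
Product: 19 (R)-17-[(tert-butyldimethylsilyl)oxy]-N-methoxy-N-methylicosa-5,8,11,14-tetraynamide, via (R)-7-(tert-butyldimethylsilyloxy)deca-1,4-diynylcopper 17 (not isolated), via 10-iodo-N-methoxy-N-methyldeca-5,8-diynamide 18 (not isolated)
Conditions: CuI, NaI, K2CO3, DMF, rt, Ar, dark
Reagents that add atoms: none
Why: K2CO3 and CuI convert the terminal alkyne of 8 into the monovalent copper acetylide 17 while NaI exchanges the bromide of 16 for iodide (18); the acetylide then attacks the primary propargylic carbon C10, by direct SN2 displacement or by oxidative addition to a trivalent copper intermediate and reductive elimination, forming the C10–C11 bond and returning CuI. The closest known reaction type is the copper-mediated coupling of terminal alkynes with propargylic halides used to build skipped polyynes. No ring is closed and no stereocentre is formed, and C17 is remote and untouched. The selectivity needed is attack at C10 (SN2) over attack at C8 (SN2', which would give an allene), and it is secured by the unhindered primary CH2–halogen terminus and the soft copper acetylide. The step must also avoid base-promoted propargyl-to-allenyl isomerisation of the 1,4-diyne units and oxidative dimerisation of the alkyne, which the weak heterogeneous carbonate base at room temperature and the exclusion of air should ensure. The product holds the complete C20 chain with C7, C10 and C13 each between two triple bonds, ready for one reduction that sets all four olefins.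

Step 9
Reactants: 19 (R)-17-[(tert-butyldimethylsilyl)oxy]-N-methoxy-N-methylicosa-5,8,11,14-tetraynamide
Product: 20 (17R,5Z,8Z,11Z,14Z)-17-[(tert-butyldimethylsilyl)oxy]-N-methoxy-N-methylicosa-5,8,11,14-tetraenamide
Conditions: H2 (1 atm, 4 equiv uptake), Pd/CaCO3 poisoned with Pb(OAc)2 (Lindlar catalyst), quinoline, EtOAc, rt
Reagents that add atoms: none
Why: Lindlar semihydrogenation adds H2 syn to each triple bond on the lead-poisoned palladium surface while quinoline slows further reduction, a reaction type well established for skipped tetraynes, so the four alkynes should give the four Z-olefins together without touching the amide N–O bond or the silyl ether.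

Step 10
Reactants: 21 phloroglucinol (benzene-1,3,5-triol)
Product: 22 1,3,5-tris(methoxymethoxy)benzene
Conditions: MOMCl, i-Pr2NEt, CH2Cl2, 0 °C to rt
Reagents that add atoms: MOMCl (chloromethyl methyl ether), COCCl
Why: O-Alkylation of the three phenols with MOMCl and an amine base gives the tris-acetal, whose oxygen atoms later direct lithiation and which is stable to organolithiums.

Step 11
Reactants: 22 1,3,5-tris(methoxymethoxy)benzene; 20 (17R,5Z,8Z,11Z,14Z)-17-[(tert-butyldimethylsilyl)oxy]-N-methoxy-N-methylicosa-5,8,11,14-tetraenamide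
Product: 24 (17R,5Z,8Z,11Z,14Z)-17-[(tert-butyldimethylsilyl)oxy]-1-[2,4,6-tris(methoxymethoxy)phenyl]icosa-5,8,11,14-tetraen-1-one, via 2,4,6-tris(methoxymethoxy)phenyllithium 23 (not isolated)
Conditions: 22 (2 equiv), n-BuLi, THF, 0 °C; then 20, −78 to 0 °C; H2O
Reagents that add atoms: none
Why: Directed ortho-lithiation of 22 between two MOM ethers (all three ring C–H are equivalent) gives 23, which adds once to the Weinreb amide because the chelated tetrahedral adduct collapses to the ketone only on aqueous quench, and the bis-allylic C–H bonds are not acidic enough to react at −78 °C.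

Step 12
Reactants: 24 (17R,5Z,8Z,11Z,14Z)-17-[(tert-butyldimethylsilyl)oxy]-1-[2,4,6-tris(methoxymethoxy)phenyl]icosa-5,8,11,14-tetraen-1-one
Product: 25 (17R,5Z,8Z,11Z,14Z)-17-hydroxy-1-(2,4,6-trihydroxyphenyl)icosa-5,8,11,14-tetraen-1-one
Conditions: HCl (1.25 M in MeOH), MeOH, 40 °C, Ar
Reagents that add atoms: none
Why: Acid-catalysed transacetalisation to methanol cleaves the three MOM ethers and acid methanolysis cleaves the TBS ether in one operation, under dilute methanolic acid that should neither isomerise the skipped Z-olefins nor affect C17.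

**Compound list**

1 | (R)-1,2-epoxypentane | CCC[C@@H]1CO1 | starting material
2 | (R)-hept-1-yn-4-ol | CCC[C@@H](O)CC#C | intermediate
3 | (R)-tert-butyl(hept-1-yn-4-yloxy)dimethylsilane | CCC[C@@H](O[Si](C)(C)C(C)(C)C)CC#C | intermediate
4 | 3-bromo-1-(trimethylsilyl)prop-1-yne | C[Si](C)(C)C#CCBr | starting material
5 | (R)-4-(tert-butyldimethylsilyloxy)hept-1-ynylcopper | CCC[C@@H](O[Si](C)(C)C(C)(C)C)CC#C[Cu] | intermediate
6 | 3-iodo-1-(trimethylsilyl)prop-1-yne | C[Si](C)(C)C#CCI | intermediate
7 | (R)-tert-butyldimethyl{[10-(trimethylsilyl)deca-6,9-diyn-4-yl]oxy}silane | CCC[C@@H](O[Si](C)(C)C(C)(C)C)CC#CCC#C[Si](C)(C)C | intermediate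
8 | (R)-tert-butyl(deca-6,9-diyn-4-yloxy)dimethylsilane | CCC[C@@H](O[Si](C)(C)C(C)(C)C)CC#CCC#C | intermediate
9 | hex-5-ynoic acid | C#CCCCC(=O)O | starting material
10 | 1-(hex-5-ynoyl)imidazole | C#CCCCC(=O)n1ccnc1 | intermediate
11 | N-methoxy-N-methylhex-5-ynamide | C#CCCCC(=O)N(C)OC | intermediate
12 | 4-chlorobut-2-yn-1-ol | OCC#CCCl | starting material
13 | 6-[methoxy(methyl)amino]-6-oxohex-1-ynylcopper | [Cu]C#CCCCC(=O)N(C)OC | intermediate
14 | 4-iodobut-2-yn-1-ol | OCC#CCI | intermediate
15 | 10-hydroxy-N-methoxy-N-methyldeca-5,8-diynamide | OCC#CCC#CCCCC(=O)N(C)OC | intermediate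
16 | 10-bromo-N-methoxy-N-methyldeca-5,8-diynamide | BrCC#CCC#CCCCC(=O)N(C)OC | intermediate
17 | (R)-7-(tert-butyldimethylsilyloxy)deca-1,4-diynylcopper | CCC[C@@H](O[Si](C)(C)C(C)(C)C)CC#CCC#C[Cu] | intermediate
18 | 10-iodo-N-methoxy-N-methyldeca-5,8-diynamide | ICC#CCC#CCCCC(=O)N(C)OC | intermediate
19 | (R)-17-[(tert-butyldimethylsilyl)oxy]-N-methoxy-N-methylicosa-5,8,11,14-tetraynamide | CCC[C@@H](O[Si](C)(C)C(C)(C)C)CC#CCC#CCC#CCC#CCCCC(=O)N(C)OC | intermediate
20 | (17R,5Z,8Z,11Z,14Z)-17-[(tert-butyldimethylsilyl)oxy]-N-methoxy-N-methylicosa-5,8,11,14-tetraenamide | CCC[C@@H](O[Si](C)(C)C(C)(C)C)C/C=C\C/C=C\C/C=C\C/C=C\CCCC(=O)N(C)OC | intermediate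
21 | phloroglucinol (benzene-1,3,5-triol) | Oc1cc(O)cc(O)c1 | starting material
22 | 1,3,5-tris(methoxymethoxy)benzene | COCOc1cc(OCOC)cc(OCOC)c1 | intermediate
23 | 2,4,6-tris(methoxymethoxy)phenyllithium | [Li]c1c(OCOC)cc(OCOC)cc1OCOC | intermediate
24 | (17R,5Z,8Z,11Z,14Z)-17-[(tert-butyldimethylsilyl)oxy]-1-[2,4,6-tris(methoxymethoxy)phenyl]icosa-5,8,11,14-tetraen-1-one | CCC[C@@H](O[Si](C)(C)C(C)(C)C)C/C=C\C/C=C\C/C=C\C/C=C\CCCC(=O)c1c(OCOC)cc(OCOC)cc1OCOC | intermediate
25 | (17R,5Z,8Z,11Z,14Z)-17-hydroxy-1-(2,4,6-trihydroxyphenyl)icosa-5,8,11,14-tetraen-1-one | CCC[C@@H](O)C/C=C\C/C=C\C/C=C\C/C=C\CCCC(=O)c1c(O)cc(O)cc1O | target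

**Count and risks**

Total step count: 12. Longest linear sequence: 8 steps (steps 1, 2, 3, 4, 8, 9, 11, 12).

Steps most likely to fail:

Step 9. The four triple bonds are reduced at different rates, so olefins formed early may be carried on to saturated units before the last alkyne is consumed, or the reduction may stall short of full conversion; double-bond migration or Z-to-E drift on palladium is a lesser risk. The fallback sets out from 15 and comes back at 20, and never reduces more than two triple bonds in one operation. Diynol 15 alone is semihydrogenated (H2, Pd/CaCO3 poisoned with Pb(OAc)2, quinoline, EtOAc) to (5Z,8Z)-10-hydroxy-N-methoxy-N-methyldeca-5,8-dienamide F1. Appel bromination (CBr4, PPh3, CH2Cl2, −20 °C) should give (5Z,8Z)-10-bromo-N-methoxy-N-methyldeca-5,8-dienamide F2, to be used at once. Copper acetylide alkylation of F2 with alkyne 8 (CuI, K2CO3, DMF, rt, through acetylide 17) still forms C10–C11, now at an allylic instead of a propargylic carbon, and should give (R,5Z,8Z)-17-[(tert-butyldimethylsilyl)oxy]-N-methoxy-N-methylicosa-5,8-dien-11,14-diynamide F3. Semihydrogenation of its two remaining triple bonds under the same catalyst should then give 20.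

Step 8. The acetylide may attack the γ-carbon (SN2') to form an allene, either skipped diyne may undergo base-promoted propargyl-to-allenyl isomerisation, or alkyne 8 may dimerise oxidatively; all are aggravated because both partners are elaborate and must be used near one to one. The fallback sets out from 8 and comes back at 19, growing the chain linearly so that the simple partner can be used in excess in each coupling. Alkyne 8 is alkylated with excess 4-chlorobut-2-yn-1-ol 12 (CuI, NaI, K2CO3, DMF, through 17 and 14) to (R)-11-[(tert-butyldimethylsilyl)oxy]tetradeca-2,5,8-triyn-1-ol F4. Appel bromination (CBr4, PPh3, CH2Cl2) should give (R)-[(14-bromotetradeca-6,9,12-triyn-4-yl)oxy](tert-butyl)dimethylsilane F5. Coupling of F5 with excess N-methoxy-N-methylhex-5-ynamide 11 (CuI, K2CO3, DMF, through acetylide 13) should give 19.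

Step 11. The hindered, strongly basic aryllithium may act as a base instead of a nucleophile (α-deprotonation of the amide, or elimination of formaldehyde from the N–OMe group), so that acyl transfer does not take place. The fallback sets out from 20 and comes back at 24, replacing acyl substitution by carbonyl addition and oxidation. Reduction of 20 with i-Bu2AlH (THF, −78 °C) should give (17R,5Z,8Z,11Z,14Z)-17-[(tert-butyldimethylsilyl)oxy]icosa-5,8,11,14-tetraenal F6. Addition of aryllithium 23 at −78 °C should give (17R,5Z,8Z,11Z,14Z)-17-[(tert-butyldimethylsilyl)oxy]-1-[2,4,6-tris(methoxymethoxy)phenyl]icosa-5,8,11,14-tetraen-1-ol F7 as both C1 epimers, which is of no consequence. Dess–Martin oxidation (NaHCO3, CH2Cl2, rt) should then give 24.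

Further compounds

F1 | step 9 | (5Z,8Z)-10-hydroxy-N-methoxy-N-methyldeca-5,8-dienamide | OC/C=C\C/C=C\CCCC(=O)N(C)OC
F2 | step 9 | (5Z,8Z)-10-bromo-N-methoxy-N-methyldeca-5,8-dienamide | BrC/C=C\C/C=C\CCCC(=O)N(C)OC
F3 | step 9 | (R,5Z,8Z)-17-[(tert-butyldimethylsilyl)oxy]-N-methoxy-N-methylicosa-5,8-dien-11,14-diynamide | CCC[C@@H](O[Si](C)(C)C(C)(C)C)CC#CCC#CC/C=C\C/C=C\CCCC(=O)N(C)OC
F4 | step 8 | (R)-11-[(tert-butyldimethylsilyl)oxy]tetradeca-2,5,8-triyn-1-ol | CCC[C@@H](O[Si](C)(C)C(C)(C)C)CC#CCC#CCC#CCO
F5 | step 8 | (R)-[(14-bromotetradeca-6,9,12-triyn-4-yl)oxy](tert-butyl)dimethylsilane | CCC[C@@H](O[Si](C)(C)C(C)(C)C)CC#CCC#CCC#CCBr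
F6 | step 11 | (17R,5Z,8Z,11Z,14Z)-17-[(tert-butyldimethylsilyl)oxy]icosa-5,8,11,14-tetraenal | CCC[C@@H](O[Si](C)(C)C(C)(C)C)C/C=C\C/C=C\C/C=C\C/C=C\CCCC=O
F7 | step 11 | (17R,5Z,8Z,11Z,14Z)-17-[(tert-butyldimethylsilyl)oxy]-1-[2,4,6-tris(methoxymethoxy)phenyl]icosa-5,8,11,14-tetraen-1-ol (both C1 epimers) | CCC[C@@H](O[Si](C)(C)C(C)(C)C)C/C=C\C/C=C\C/C=C\C/C=C\CCCC(O)c1c(OCOC)cc(OCOC)cc1OCOC
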